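## Retrosynthetic overview

1. Target 23 comes from O9‑directed epoxidation of the C10 vinyl group of 22. The cis‑fused α‑methylene lactone comes from intramolecular SN2 of the C12 carboxylate on an 8α‑bromo‑9‑ketone, followed by reduction of the 9‑ketone.
2. The C5–C4 and C10–C1 bonds come from a one‑pot alkoxide‑directed conjugate addition/aldol on 4‑hydroxy enone 6. The acrolein unit enters as its diethyl acetal, and the free C6 hydroxyl is then angeloylated.
3. Enone 6 comes from Kornblum–DeLaMare opening of endoperoxide 5, itself the [4+2] cycloadduct of singlet oxygen with diene 4 (Shapiro reaction of (S)‑carvone tosylhydrazone). This cycloaddition is the key step: it installs O6 and O9 and relays carvone's stereocentre.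
4. Ring order: the carbocycle is bought in (S)‑carvone (its C5 becomes target C7); the 2,3‑dioxabicyclo[2.2.2]octene forms by cycloaddition and is opened; the γ‑lactone closes next; the oxirane comes last.

Assumption/convention: the target is taken exactly as drawn, (1S,5R,6S,7R,8R,9S,10S) with a (Z)‑2‑methylbut‑2‑enoate (angelate); ring carbons carry the target's elemane numbers (C5–C10) throughout, and β means the face of the C7 side chain (H‑7 is α).

## Route

Step 1
Reactants: 1 (S)-(+)-carvone
Product: 2 N'-[(5S)-2-methyl-5-(prop-1-en-2-yl)cyclohex-2-en-1-ylidene]-4-methylbenzenesulfonohydrazide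
Conditions: TsNHNH2, EtOH, cat. AcOH, 50 °C; crystallise
Reagents that add atoms: p-toluenesulfonyl hydrazide, Cc1ccc(cc1)S(=O)(=O)NN
Why: Simple hydrazone condensation at the enone carbonyl; the carvone stereocentre (future C7) is not touched.

Step 2
Reactants: 2 carvone tosylhydrazone
Product: 4 (5S)-2-methyl-5-(prop-1-en-2-yl)cyclohexa-1,3-diene, via alkenyllithium 3 (not isolated)
Conditions: MeLi (2.2 equiv), Et2O, 0 °C → rt; H2O
Reagents that add atoms: methyllithium, [Li]C (its lithium is carried only by intermediate 3)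
Why: Shapiro reaction: the only α‑CH2 (future C6) is deprotonated, sulfinate and N2 are lost, and protonation of the dienyllithium gives the C6=C5–C10=C9 diene without touching C7.

Step 3
Reactants: 4 diene
Product: 6 (4S,5R)-4-hydroxy-2-methyl-5-(prop-1-en-2-yl)cyclohex-2-en-1-one, via endoperoxide 5 (not isolated)
Conditions: O2, tetraphenylporphyrin (cat.), visible light, CH2Cl2, −30 °C; then Et3N, 0 °C → rt
Reagents that add atoms: dioxygen, O=O
Why: [4+2] cycloaddition of singlet oxygen across C6/C9 on the face anti to the C7 isopropenyl sets the 6α‑oxygen; Kornblum–DeLaMare rearrangement (Et3N removes the less hindered bridgehead H‑9) then gives the C9 ketone and the free 6α‑OH.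

Step 4
Reactants: 6 hydroxy enone; 7 2-bromo-3,3-diethoxyprop-1-ene
Product: 10 hydroxymethyl ketone (C9 ketone; C10 α-CH3/β-CH2OH; C5 α-C(=CH2)CH(OEt)2; C6 α-OH; C7 β-isopropenyl), via Grignard reagent 8 (not isolated), via magnesium enolate 9 (not isolated)
Conditions: 7, Mg, LiCl, THF, 0 °C (gives 8, 2.3 equiv); add 6, THF, −78 → −20 °C; CH2O (gas), −78 °C; aq NH4Cl
Reagents that add atoms: magnesium, [Mg] (carried only by intermediates 8 and 9); formaldehyde, C=O
Why: Alkoxide‑directed conjugate (Michael) addition: the magnesium alkoxide of O6 binds a second equivalent of 8 and delivers the alkenyl group to C5 on the α face (syn to O6, anti to the C7 isopropenyl), and the resulting enolate undergoes aldol addition to formaldehyde at C10 anti to the new C5 substituent, giving the quaternary centre with CH2OH β.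

Step 5
Reactants: 10 hydroxymethyl ketone
Product: 11 keto aldehyde (C10 β-CHO; otherwise as 10)
Conditions: TEMPO (cat.), PhI(OAc)2, CH2Cl2, rt
Reagents that add atoms: none
Why: Oxoammonium (TEMPO) oxidation is selective for the primary alcohol over the hindered secondary C6 hydroxyl, and C10 is quaternary so nothing can epimerise.

Step 6
Reactants: 11 keto aldehyde
Product: 12 vinyl ketone (C10 β-CH=CH2; C6 α-OH free)
Conditions: Ph3PCH3Br, KHMDS (2.2 equiv of ylide), THF, −78 → 0 °C
Reagents that add atoms: methyltriphenylphosphonium bromide, C[P+](c1ccccc1)(c1ccccc1)c1ccccc1.[Br-]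
Why: Wittig methylenation takes the aldehyde far faster than the C9 ketone, which is flanked by the quaternary C10.

Step 7
Reactants: 12 vinyl ketone; 13 angelic acid
Product: 14 angelate ester (C6 α-O-angeloyl; C9 ketone; C10 β-vinyl)
Conditions: 13, 2,4,6-trichlorobenzoyl chloride, Et3N, toluene, rt; then 12, toluene, 80 °C
Reagents that add atoms: none
Why: Yamaguchi‑type mixed‑anhydride acylation without a nucleophilic catalyst keeps the Z double bond, and acylation on oxygen retains the C6 configuration.

Step 8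
Reactants: 14 angelate ester
Product: 16 8α-bromo ketone, via silyl enol ether 15 (not isolated)
Conditions: LiHMDS, TMSCl, THF, −78 °C; then NBS, −78 → 0 °C
Reagents that add atoms: chlorotrimethylsilane, C[Si](C)(C)Cl (its silicon is carried only by intermediate 15); N-bromosuccinimide, BrN1C(=O)CCC1=O
Why: The ketone can enolise only toward C8 (C10 is quaternary), and electrophilic bromination of the silyl enol ether occurs anti to the adjacent C7 isopropenyl to give the 8α‑bromide.

Step 9
Reactants: 16 8α-bromo ketone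
Product: 18 enal (C7 β-C(=CH2)CHO), via allylic alcohol 17 (not isolated)
Conditions: SeO2 (cat.), t-BuOOH, CH2Cl2, rt; then MnO2, CH2Cl2, rt
Reagents that add atoms: selenium dioxide, O=[Se]=O (oxygen carrier); tert-butyl hydroperoxide, CC(C)(C)OO
Why: Riley allylic oxidation (ene reaction then [2,3]‑sigmatropic shift) attacks the methyl of the only isopropenyl group, since the vinyl group has no allylic hydrogen and the other alkenes are electron‑poor; MnO2 converges alcohol and aldehyde to the enal.

Step 10
Reactants: 18 enal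
Product: 20 keto lactone (cis-fused 8β,12-olide; C9 ketone), via acrylic acid 19 (not isolated)
Conditions: NaClO2, NaH2PO4, 2-methylbut-2-ene, t-BuOH/H2O, 0 °C; then K2CO3, DMF, rt
Reagents that add atoms: sodium chlorite, [Na+].[O-]Cl=O
Why: Pinnick oxidation gives the acrylic acid, whose carboxylate displaces the ketone‑activated 8α‑bromide by intramolecular SN2 (5‑exo‑tet, inversion), so the lactone oxygen ends up β and cis to C11.

Step 11
Reactants: 20 keto lactone
Product: 22 9β-hydroxy enal (C5 α-C(=CH2)CHO), via acetal alcohol 21 (not isolated)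
Conditions: NaBH4, CeCl3·7H2O, EtOH, −40 °C; then PPTS, acetone/H2O, rt
Reagents that add atoms: water, O
Why: Luche reduction is 1,2‑selective (methylene lactone and angelate survive) and hydride attacks the convex α face opposite the cis‑fused lactone to give the 9β‑alcohol; mild acetal hydrolysis then frees the enal.

Step 12
Reactants: 22 9β-hydroxy enal
Product: 23 target CNP0113462.5
Conditions: VO(acac)2 (cat.), t-BuOOH, CH2Cl2, 0 °C → rt
Reagents that add atoms: tert-butyl hydroperoxide, CC(C)(C)OO
Why: Hydroxyl‑directed (homoallylic) vanadium‑catalysed epoxidation touches only the electron‑rich vinyl group; the vanadate ester on O9 delivers oxygen to the vinyl face turned toward C9 in the rotamer that eclipses C2 with the C10 methyl, which gives the (1S) oxirane.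

## Compound list

1 | (S)-(+)-carvone, (5S)-2-methyl-5-(prop-1-en-2-yl)cyclohex-2-en-1-one | C1[C@H](C(C)=C)CC(=O)C(C)=C1 | starting material
2 | carvone tosylhydrazone | C1[C@H](C(C)=C)CC(=NNS(=O)(=O)c2ccc(C)cc2)C(C)=C1 | intermediate
3 | [(5S)-2-methyl-5-(prop-1-en-2-yl)cyclohexa-1,3-dien-3-yl]lithium | C1[C@H](C(C)=C)C=C([Li])C(C)=C1 | intermediate
4 | (5S)-2-methyl-5-(prop-1-en-2-yl)cyclohexa-1,3-diene | C1[C@H](C(C)=C)C=CC(C)=C1 | intermediate
5 | (1S,4S,7R)-5-methyl-7-(prop-1-en-2-yl)-2,3-dioxabicyclo[2.2.2]oct-5-ene (O–O bridge anti to isopropenyl) | C1[C@H](C(C)=C)[C@@H]2C=C(C)[C@H]1OO2 | intermediate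
6 | (4S,5R)-4-hydroxy-2-methyl-5-(prop-1-en-2-yl)cyclohex-2-en-1-one (OH trans to isopropenyl) | C1[C@H](C(C)=C)[C@@H](O)C=C(C)C1=O | intermediate
7 | 2-bromo-3,3-diethoxyprop-1-ene | C=C(Br)C(OCC)OCC | starting material
8 | (3,3-diethoxyprop-1-en-2-yl)magnesium bromide | C=C([Mg]Br)C(OCC)OCC | intermediate
9 | bis(bromomagnesium) C6-alkoxide C9-enolate after 1,4-addition (C5 side chain α) | C1[C@H](C(C)=C)[C@@H](O[Mg]Br)[C@@H](C(=C)C(OCC)OCC)C(C)=C1O[Mg]Br | intermediate
10 | hydroxymethyl ketone: C9 ketone, C10 α-CH3/β-CH2OH, C5 α-C(=CH2)CH(OEt)2, C6 α-OH, C7 β-isopropenyl | C1[C@H](C(C)=C)[C@@H](O)[C@@H](C(=C)C(OCC)OCC)[C@](C)(CO)C1=O | intermediate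
11 | keto aldehyde: as 10 with C10 β-CHO | C1[C@H](C(C)=C)[C@@H](O)[C@@H](C(=C)C(OCC)OCC)[C@](C)(C=O)C1=O | intermediate
12 | vinyl ketone: as 10 with C10 β-CH=CH2 | C1[C@H](C(C)=C)[C@@H](O)[C@@H](C(=C)C(OCC)OCC)[C@](C)(C=C)C1=O | intermediate
13 | angelic acid, (2Z)-2-methylbut-2-enoic acid | C/C=C(/C)C(=O)O | starting material
14 | angelate ester: as 12 with C6 α-O-angeloyl | C1[C@H](C(C)=C)[C@@H](OC(=O)/C(C)=C\C)[C@@H](C(=C)C(OCC)OCC)[C@](C)(C=C)C1=O | intermediate
15 | trimethylsilyl enol ether of 14 (C8=C9–OTMS) | C=1[C@H](C(C)=C)[C@@H](OC(=O)/C(C)=C\C)[C@@H](C(=C)C(OCC)OCC)[C@](C)(C=C)C=1O[Si](C)(C)C | intermediate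
16 | 8α-bromo ketone (Br trans to the C7 isopropenyl) | [C@H]1(Br)[C@H](C(C)=C)[C@@H](OC(=O)/C(C)=C\C)[C@@H](C(=C)C(OCC)OCC)[C@](C)(C=C)C1=O | intermediate
17 | allylic alcohol: as 16 with C7 β-C(=CH2)CH2OH | [C@H]1(Br)[C@H](C(=C)CO)[C@@H](OC(=O)/C(C)=C\C)[C@@H](C(=C)C(OCC)OCC)[C@](C)(C=C)C1=O | intermediate
18 | enal: as 16 with C7 β-C(=CH2)CHO | [C@H]1(Br)[C@H](C(=C)C=O)[C@@H](OC(=O)/C(C)=C\C)[C@@H](C(=C)C(OCC)OCC)[C@](C)(C=C)C1=O | intermediate
19 | acrylic acid: as 16 with C7 β-C(=CH2)CO2H | [C@H]1(Br)[C@H](C(=C)C(=O)O)[C@@H](OC(=O)/C(C)=C\C)[C@@H](C(=C)C(OCC)OCC)[C@](C)(C=C)C1=O | intermediate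
20 | keto lactone: cis-fused 8β,12-olide, C9 ketone, C6 α-angelate, C5 α-acetal side chain, C10 β-vinyl | C=C1C(=O)O[C@@H]2[C@H]1[C@@H](OC(=O)/C(C)=C\C)[C@@H](C(=C)C(OCC)OCC)[C@](C)(C=C)C2=O | intermediate
21 | acetal alcohol: as 20 with 9β-OH | C=C1C(=O)O[C@@H]2[C@H]1[C@@H](OC(=O)/C(C)=C\C)[C@@H](C(=C)C(OCC)OCC)[C@](C)(C=C)[C@@H]2O | intermediate
22 | 9β-hydroxy enal: as 21 with C5 α-C(=CH2)CHO | C=C1C(=O)O[C@@H]2[C@H]1[C@@H](OC(=O)/C(C)=C\C)[C@@H](C(=C)C=O)[C@](C)(C=C)[C@@H]2O | intermediate
23 | CNP0113462.5, (1S,5R,6S,7R,8R,9S,10S)-1,2-epoxy-6-angeloyloxy-9-hydroxy-15-oxoelema-3,11(13)-dien-8,12-olide | C=C1C(=O)O[C@@H]2[C@H]1[C@@H](OC(=O)/C(C)=C\C)[C@@H](C(=C)C=O)[C@](C)([C@H]1CO1)[C@@H]2O | target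

## Step count and risks

Total step count: 12. Longest linear sequence: 12 steps, from (S)-carvone 1 to 23.

Three steps most likely to fail:

Step 4 (directed conjugate addition/aldol). The Grignard reagent may add 1,2, may add to the β face, or 6 may dehydrate toward a phenol. The fallback replaces alkoxide delivery by a covalently attached phosphine directing group. It sets out from 6 and comes back at 10. The C6 hydroxyl of 6 is esterified with 2-(diphenylphosphanyl)benzoic acid (DCC, DMAP, CH2Cl2) to give the phosphine ester F1. Reagent 8 is then added with CuBr·SMe2, so that the monovalent copper alkenyl species is held by the phosphine and transferred to C5 from the ester-bearing α face; the enolate is quenched with CH2O to give the hydroxymethyl ketone phosphine ester F2. The directing ester is removed with K2CO3 in MeOH at 0 °C, which returns 10.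

Step 3 (cycloaddition and opening of the endoperoxide). Facial selectivity of singlet oxygen may be only moderate, and Et3N may open 5 the other way or dehydrate the product. The fallback replaces the base-induced rearrangement by reduction and a chemoselective oxidation. It sets out from 5 and comes back at 6. The endoperoxide is reduced with thiourea in MeOH to the cis-enediol F3, which is purified from the minor facial isomer at this stage. MnO2 in CH2Cl2 then oxidises only the less hindered allylic alcohol at C9, giving 6.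

Step 10 (lactone closure by bromide displacement). The bromide may have the wrong configuration, or may not survive steps 9 and 10. The fallback avoids the halide altogether. It sets out from 14 and comes back at 20. The isopropenyl group of 14 is oxidised directly (SeO2 cat., t-BuOOH, then MnO2) to the keto enal F4, and Pinnick oxidation gives the keto acid F5. The lactone is then closed oxidatively with the trivalent iodine reagent PhI(OH)OTs (MeCN, NaHCO3, rt): the enol attacks iodine anti to the C7 side chain and the carboxylate displaces iodobenzene with inversion, giving 20.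

Further compounds
F1 | step 4 | 2-(diphenylphosphanyl)benzoate ester of 6 at O6 | C1[C@H](C(C)=C)[C@@H](OC(=O)c2ccccc2P(c2ccccc2)c2ccccc2)C=C(C)C1=O
F2 | step 4 | 2-(diphenylphosphanyl)benzoate ester of 10 at O6 | C1[C@H](C(C)=C)[C@@H](OC(=O)c2ccccc2P(c2ccccc2)c2ccccc2)[C@@H](C(=C)C(OCC)OCC)[C@](C)(CO)C1=O
F3 | step 3 | cis-enediol: 2-methyl-5-(prop-1-en-2-yl)cyclohex-2-ene-1,4-diol, both OH α (anti to isopropenyl) | C1[C@H](C(C)=C)[C@@H](O)C=C(C)[C@H]1O
F4 | step 10 | keto enal: as 14 with C7 β-C(=CH2)CHO, no bromide | C1[C@H](C(=C)C=O)[C@@H](OC(=O)/C(C)=C\C)[C@@H](C(=C)C(OCC)OCC)[C@](C)(C=C)C1=O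
F5 | step 10 | keto acid: as 14 with C7 β-C(=CH2)CO2H, no bromide | C1[C@H](C(=C)C(=O)O)[C@@H](OC(=O)/C(C)=C\C)[C@@H](C(=C)C(OCC)OCC)[C@](C)(C=C)C1=O
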